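## Structural features

The target is robinetinidol-(4β→6)-gallocatechin. It is a 5-deoxy flavan-3-ol (ring A with one 7-OH, heterocycle C, pyrogallol ring B) whose C4 is bonded to C6 of ring D of a gallocatechin unit (rings D, F, E). There are five stereocentres in two groups. C2/C3 of ring F are (2R,3S) and trans, as in (+)-gallocatechin. The contiguous triad of ring C is C2 (R), C3 (S), C4 (R), that is 2,3-trans-3,4-cis, with C4 a diarylmethine between two ortho-oxygenated arenes. The free compound is fragile: eleven hydroxyls, two pyrogallol rings that oxidise in air and base, two benzylic C2–O1 ether bonds that open or epimerise, and an interflavanyl C4–C6 bond that strong acid can cleave. It should therefore appear only in the last step. The real difficulties are three: the link must go to C6 of ring D although C8 is the more nucleophilic position; the C3 oxygen and the ring D aryl group must be cis, which is the minor outcome when a C4 cation is captured by an arene; and C4 must be fixed relative to stereocentres far away in ring F. The key step exploits the fact that O1–C8a–C4a–C4 of ring C is the skeleton of an ortho-quinone methide of ring A, while C2–C3, both oxygen-bearing once ring B is removed, is a cis-enediol ether. Ring C is thus a [4+2] retron, and the acetal carbon C2 left by the cycloaddition can take ring B from the face opposite to its two neighbours.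

## Logic of the disconnections

26 ⇒ 25. The ten O–benzyl bonds are cut and the C8–H of ring D is exchanged for C8–Br. All phenols and the ring F alcohol then carry one kind of protecting group, and the halogen that enforced C6 regiochemistry leaves in the same operation. The forward step must cleave ten ethers and one aryl bromide without opening the benzylic C2–O1 bonds.

25 ⇒ 24 ⇒ 16 + 21. The C2–aryl bond of ring C is cut and the C3 hydroxyl is written as a participating ester. Since C2 is at the acetal oxidation level after the cycloaddition, ring B is best brought in as a nucleophile onto a C2 cation equivalent. This turns ring B into a simple arylmetal and derives the C2 configuration from C3 and C4. The forward step must substitute trans to the C3 oxygen and to the C4 aryl group without eliminating to a chromene.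

16 ⇒ 15 ⇒ 14. The two esters are traced back to the cyclic ketal by functional-group interchange. This connects the arylation substrate to the direct cycloadduct. The hydrolysis must spare the benzyl ethers, the aryl bromide and the diarylmethine.

14 ⇒ 9 + 12. The C3–C4 and O1–C2 bonds are cut. This removes ring C and three stereocentres at once, and sets the 3,4-cis relationship through an endo cycloaddition in place of a cation capture. The precursors are a benzhydrol and a symmetric two-carbon enediol unit. The forward step needs an E-configured quinone methide, endo approach, and a chiral acid that selects one face.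

9 ⇒ 5 + 6. The bond between the carbinol carbon and C6 of ring D is cut, with the metal placed on ring D. Ring A then arrives as an aldehyde whose ortho-phenol needs no protecting group, so the free phenol of 9 is obtained without an acidic unmasking. 6 is purchasable with the correct oxygen pattern. The forward step needs iodine–magnesium exchange that leaves the C8 bromide alone, and addition to an aldehyde that carries a phenolate.

5 ⇒ 4 ⇒ 3. The C6–I and C8–Br bonds are cut. The first halogen blocks the more reactive C8 position and the second marks C6 for metalation. The first halogenation must go to C8 only and the second to C6 in preference to ring E.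

3 ⇒ 2 ⇒ 1. The six O–benzyl bonds are cut, in two stages (phenols, then the secondary alcohol) to avoid C-alkylation of ring D. This reaches the natural product 1, which supplies rings D, E, F and two stereocentres.

12 ⇒ 11 ⇒ 10. The ring double bond is traced to C–Cl/C–H and the chloride to a C–H bond. The forward steps are a radical chlorination at the carbon next to oxygen and a base-induced elimination.

21 ⇒ 19 ⇒ 18 ⇒ 17. The C–Zn bond is traced to C–Br, the benzyl ethers to free phenols, and these to methyl ethers. The forward steps must keep the bromine at C5 of the pyrogallol ring, where direct bromination would not put it.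

## Other disconnections considered

Alternative 1: Both O1–C2 bonds (rings C and F) are cut, leading back to the bis-epoxide diphenol A2. In the forward step, acid makes the ring A phenol and the ring D phenol attack the benzylic carbons of the two trans-epoxides with inversion, giving the nona-O-benzyl compound A1.
- In favour: two rings close in one operation; both C2 centres come from epoxide geometry; no blocking halogen and no natural flavan-3-ol are needed; A1 is one hydrogenolysis away from the target, which is better than the end-game from 14.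
- Against: the electron-rich benzylic epoxide carbons react with SN1 character, so inversion may leak at two centres, and 5-exo opening to dihydrobenzofurans competes with 6-endo closure. A2 itself needs the C4 diarylmethine centre, two stereoselective epoxidations of very electron-rich styrenes, and a pentasubstituted ring D built from scratch.
- Comparison: on structure the two plans are equal in using only benzyl ethers. On mechanism the chosen plan sets the 3,4-cis relationship by the endo rule of a cycloaddition, while this alternative must set C3/C4 in an open chain. On step economy the chosen plan is shorter, because 1 delivers rings D, E, F and two stereocentres ready-made.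

Alternative 2: The O1–C2 bond of ring F is cut, leading back to the 1,3-diarylpropan-2-ol A4, assembled around a purchasable enantiopure three-carbon epoxide linchpin. In the forward step, Ag2O oxidises the 4-hydroxy-3,5-dibenzyloxybenzyl group to a para-quinone methide and the ring D phenol adds to the methide carbon, giving A3 with a new C2 centre.
- In favour: the oxidative cyclisation is mild and of a known type; C3 of ring F comes from a cheap chiral building block; the plan does not depend on the supply of 1, a point on which it is better.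
- Against: it solves the easy half. The whole upper unit, including the 3,4-cis triad, must already be in place. Two particular phenols must be free among eleven oxygens. Ag2O must oxidise one ring among several electron-rich ones. The 2,3-trans outcome rests on the preference of the cyclisation, not on a directing element.
- Comparison: on structure it needs an extra silyl ether and differentiated phenols, where the chosen plan needs one protecting-group type. On mechanism it is equal in reliability for the ring closure but leaves the hard stereotriad unaddressed. On step economy it is longer, since the lower unit is made instead of bought.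

Alternative 3: The O1–C8a aryl ether bond of ring C is cut, leading back to the open-chain bromo alcohol A6. In the forward step, CuI with 1,10-phenanthroline and Cs2CO3 couples the C2 alkoxide with the ring A aryl bromide, with retention at C2, to give A5.
- In favour: ring closure does not touch any stereocentre, so the configuration of the acyclic triad is transferred without an ionisable C2 intermediate. This is better than the anomeric substitution of step 14 in configurational security, and the reaction class is established for chromans.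
- Against: the acyclic triad with a diarylmethine next to two oxygenated carbons must be built with full control, which moves the main problem elsewhere. Hot basic copper conditions invite β-elimination of the C3 benzyloxy group and loss of the halide. The methoxymethyl and silyl ethers of A5 require an acidic deprotection on an acid-sensitive 4-arylflavan in addition to hydrogenolysis.
- Comparison: on structure it is worse (three protecting-group types and an extra end-game step). On mechanism it is equal or better for the ring closure, but weaker for the 3,4-relationship. On step economy it is worse, because one cycloaddition of the chosen plan replaces a multi-step construction of the stereotriad.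

Key step: step 8

Remarks on the chemistry:
- (+)-Gallocatechin is taken as the purchasable natural (2R,3S) enantiomer.
- The enantiomer of the phosphoric acid that favours the required face of the methide cannot be assigned in advance for this substrate. The (R) acid is written, and the (S) acid would take its place if the (R) acid favoured the other face.
- The adduct 14, written all-cis (2S,3S,4R), gives the (2R,3S,4R) upper unit of 26 after inversion at C2; no structure needed correction.
- The benzhydrol 9 is reached with the metal on ring D and the aldehyde on ring A, so that its ortho-phenol is never protected.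

Abbreviations: Bn = benzyl; TBP = 3,4,5-tris(benzyloxy)phenyl; LU = (2R,3S)-8-bromo-3,5,7-tris(benzyloxy)-2-(TBP)chroman-6-yl.

## Steps

Step 1
Reactants: 1 (+)-gallocatechin
Product: 2 (2R,3S)-5,7-bis(benzyloxy)-2-(TBP)chroman-3-ol
Conditions: BnBr (5.5 equiv), K2CO3, DMF, argon, 0 °C → rt
Reagents that add atoms: benzyl bromide, BrCc1ccccc1
Why: Williamson etherification; carbonate deprotonates only the five phenols, and low temperature with exclusion of air limits C-benzylation of ring D, oxidation of ring E and base-induced epimerisation at C2.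

Step 2
Reactants: 2 (2R,3S)-5,7-bis(benzyloxy)-2-(TBP)chroman-3-ol
Product: 3 (2R,3S)-3,5,7-tris(benzyloxy)-2-(TBP)chroman
Conditions: NaH, BnBr, tetrabutylammonium iodide (cat.), DMF, 0 °C → rt
Reagents that add atoms: benzyl bromide, BrCc1ccccc1
Why: Williamson etherification of the secondary alkoxide; with no phenoxide left, neither ring opening nor C-alkylation can compete.

Step 3
Reactants: 3 (2R,3S)-3,5,7-tris(benzyloxy)-2-(TBP)chroman
Product: 4 (2R,3S)-8-bromo-3,5,7-tris(benzyloxy)-2-(TBP)chroman
Conditions: NBS (1.0 equiv), CH2Cl2, −78 → 0 °C, dark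
Reagents that add atoms: N-bromosuccinimide, O=C1CCC(=O)N1Br
Why: Electrophilic aromatic bromination; in O-benzylated flavan-3-ols C8 is the more nucleophilic and less hindered position of ring D (C6 lies between two benzyloxy groups), and ring E is far less activated.

Step 4
Reactants: 4 (2R,3S)-8-bromo-3,5,7-tris(benzyloxy)-2-(TBP)chroman
Product: 5 (2R,3S)-8-bromo-6-iodo-3,5,7-tris(benzyloxy)-2-(TBP)chroman
Conditions: NIS (1.1 equiv), CF3CO2H (cat.), MeCN/CH2Cl2, 0 °C → rt, dark
Reagents that add atoms: N-iodosuccinimide, O=C1CCC(=O)N1I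
Why: Electrophilic aromatic iodination at the only free position of ring D, which is ortho to two ether oxygens and para to O1 and so more reactive than C2'/C6' of ring E; the reaction parallels the known 6,8-dihalogenation of such rings.

Step 5
Reactants: 5 (2R,3S)-8-bromo-6-iodo-3,5,7-tris(benzyloxy)-2-(TBP)chroman; 6 4-(benzyloxy)-2-hydroxybenzaldehyde
Product: 9 (4-benzyloxy-2-hydroxyphenyl)(LU)methanol (both carbinol epimers), via C6 arylmagnesium chloride 7 (not isolated), via aldehyde magnesium phenolate 8 (not isolated)
Conditions: 5, i-PrMgCl·LiCl (1.05 equiv), THF, −30 → −10 °C; separately 6, t-BuMgCl (1.0 equiv), THF, −40 °C; combine, −20 °C → rt; pH 7 phosphate buffer; chromatography on Et3N-deactivated silica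
Reagents that add atoms: none
Why: Iodine–magnesium exchange is much faster at the aryl iodide than at the electron-rich aryl bromide, and the arylmagnesium adds 1,2 to the magnesium-chelated salicylaldehyde. The phenol is masked only as its salt and returns on neutral work-up, and the unselective carbinol centre is erased on ionisation in step 8.

Step 6
Reactants: 10 2,2-dimethyl-1,3-dioxolane
Product: 11 4-chloro-2,2-dimethyl-1,3-dioxolane (racemic)
Conditions: SO2Cl2 (1.0 equiv), 2,2'-azobis(2-methylpropionitrile) (cat.), neat, 60 °C, N2 sweep; distillation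
Reagents that add atoms: sulfuryl chloride, O=S(=O)(Cl)Cl
Why: Free-radical chain chlorination; hydrogen abstraction is fastest at the ring C–H next to oxygen, while the methyl groups are unactivated.

Step 7
Reactants: 11 4-chloro-2,2-dimethyl-1,3-dioxolane
Product: 12 2,2-dimethyl-1,3-dioxole
Conditions: KOt-Bu, tetraglyme, 0 → 80 °C, product distilled out under N2, stored over K2CO3 at −20 °C
Reagents that add atoms: none
Why: E2 dehydrochlorination of the α-chloro ether by a hindered base, the same way vinylene carbonate is made from its chloro precursor; the volatile acid-sensitive product leaves the basic medium by distillation.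

Step 8
Reactants: 9 (4-benzyloxy-2-hydroxyphenyl)(LU)methanol; 12 2,2-dimethyl-1,3-dioxole
Product: 14 (2S,3S,4R)-7-benzyloxy-4-(LU)-2,3-O-isopropylidenechroman-2,3-diol (acetonide oxygens and C4 aryl group all cis), via ortho-quinone methide 13 (not isolated)
Conditions: (R)-3,3'-bis(2,4,6-triisopropylphenyl)-1,1'-binaphthalene-2,2'-diyl hydrogen phosphate (10 mol %), 12 (5 equiv), 5 Å MS, toluene, −20 → 0 °C, slow addition of 9
Reagents that add atoms: none
Why: Proposed new method: the phosphoric acid ionises the doubly activated benzhydrol, the sieves take up the water, and the E-configured ortho-quinone methide 13 (bulky ring D aryl group turned away from the carbonyl oxygen) stays hydrogen-bonded to the chiral phosphate. The closest known reaction type is the chiral phosphoric acid-catalysed inverse-electron-demand [4+2] cycloaddition of in situ ortho-quinone methides with enol ethers and enamides, together with uncatalysed hetero-Diels–Alder additions of 1-oxadienes to 2,2-dimethyl-1,3-dioxole; combining this catalysis with a 1,3-dioxole is the untested element. The electron-rich dioxole attacks the methide carbon (C3–C4 bond leading) and the carbonyl oxygen closes onto the developing oxocarbenium carbon (O1–C2) in one asynchronous suprafacial event, so ring C is closed by cycloaddition as a six-membered ring cis-fused to the dioxolane. C2 and C3 are cis by necessity, because the cis geometry of the cyclic alkene is carried over. The C3/C4 relationship follows from the endo transition state, in which both dioxole oxygens lie under the cationic heterodiene, so that the C3 oxygen and the C4 aryl group end up cis. The absolute sense at C4 (R), and with it at C3 and C2, comes from the phosphate, which covers one face of the bound methide; since the lower unit is enantiopure, a wrong-face adduct is a diastereomer and can be removed. The step therefore needs E geometry, endo approach and face selection; regiochemistry cannot arise with a symmetric dienophile, and the C8 bromine and full O-benzylation leave no nucleophilic site for Friedel–Crafts self-condensation of the cation.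

Step 9
Reactants: 14 (2S,3S,4R)-7-benzyloxy-4-(LU)-2,3-O-isopropylidenechroman-2,3-diol
Product: 15 (3S,4R)-7-benzyloxy-4-(LU)chroman-2,3-diol (hemiacetal, both C2 epimers)
Conditions: AcOH/H2O/THF (4:1:1), 45 °C
Reagents that add atoms: none
Why: Acid hydrolysis of the isopropylidene ketal, which cleaves at the ketal carbon through the tertiary oxocarbenium ion, so that the oxygen of water leaves in acetone and 15 gains only hydrogen. Benzyl ethers, the aryl bromide and the C3/C4 centres are inert to dilute acetic acid.

Step 10
Reactants: 15 (3S,4R)-7-benzyloxy-4-(LU)chroman-2,3-diol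
Product: 16 (3S,4R)-7-benzyloxy-4-(LU)chroman-2,3-diyl dipivalate (both C2 epimers)
Conditions: PivCl (4 equiv), pyridine, 4-(dimethylamino)pyridine (cat.), CH2Cl2, 0 → 40 °C
Reagents that add atoms: pivaloyl chloride, CC(C)(C)C(Cl)=O
Why: Nucleophilic acyl substitution at the hemiacetal and the secondary hydroxyl of the cyclic form; the anomeric mixture is of no consequence, because both epimers converge in step 14.

Step 11
Reactants: 17 5-bromo-1,2,3-trimethoxybenzene
Product: 18 5-bromobenzene-1,2,3-triol
Conditions: BBr3 (3.5 equiv), CH2Cl2, −78 °C → rt; then H2O, argon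
Reagents that add atoms: none
Why: Lewis acid-mediated cleavage of aryl methyl ethers (bromide attacks the O-methyl group of the boron complex); the aryl bromide is untouched.

Step 12
Reactants: 18 5-bromobenzene-1,2,3-triol
Product: 19 5-bromo-1,2,3-tris(benzyloxy)benzene
Conditions: BnBr (3.3 equiv), K2CO3, DMF, argon, rt → 50 °C
Reagents that add atoms: benzyl bromide, BrCc1ccccc1
Why: Williamson etherification of the three phenols; this places the halogen meta to two oxygens, where direct bromination of the triether would not.

Step 13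
Reactants: 19 5-bromo-1,2,3-tris(benzyloxy)benzene
Product: 21 (TBP)zinc bromide, as its LiBr complex in solution, used at once, via aryllithium 20 (not isolated)
Conditions: n-BuLi (1.0 equiv), toluene/n-Bu2O, −30 °C; then ZnBr2·LiBr (1.0 equiv) in n-Bu2O, −30 °C → rt
Reagents that add atoms: zinc bromide, Br[Zn]Br
Why: Bromine–lithium exchange followed by transmetalation to zinc; the weakly coordinating solvent pair keeps the zinc reagent Lewis acidic enough for step 14.

Step 14
Reactants: 16 (3S,4R)-7-benzyloxy-4-(LU)chroman-2,3-diyl dipivalate; 21 (TBP)zinc bromide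
Product: 24 (2R,3S,4R)-7-benzyloxy-2-(TBP)-4-(LU)chroman-3-yl pivalate, via chroman-2-yl bromide 22 (not isolated), via dioxolanium bromide 23 (not isolated)
Conditions: 16, Me3SiBr (1.5 equiv), ZnBr2 (cat.), toluene, 0 °C → rt, concentrate; then 21 (2 equiv), toluene/n-Bu2O, 85 °C
Reagents that add atoms: none
Why: Proposed new method: Me3SiBr/ZnBr2 exchanges the anomeric pivalate for bromide (22), the C3 pivalate displaces bromide to give the cis-fused dioxolanium ion 23 on the face of the C3 oxygen, and the arylzinc bromide delivers ring B to C2 from the opposite face, anti to both the C3 oxygen and the pseudo-axial C4 aryl group, which sets C2 (R) and the 2,3-trans relationship. The closest known reaction type is the 1,2-trans-selective C-arylation of 2-O-pivaloyl glycosyl bromides with arylzinc reagents in toluene/dibutyl ether; a chroman-2-yl donor, whose ring oxygen is an aryl ether oxygen, has not been used in it.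

Step 15
Reactants: 24 (2R,3S,4R)-7-benzyloxy-2-(TBP)-4-(LU)chroman-3-yl pivalate
Product: 25 (2R,3S,4R)-7-benzyloxy-2-(TBP)-4-(LU)chroman-3-ol
Conditions: i-Bu2AlH (3 equiv), CH2Cl2, −78 °C; aq. potassium sodium tartrate
Reagents that add atoms: none
Why: Reductive cleavage of the hindered ester by the aluminium hydride; no basic medium is involved, so C2 cannot epimerise, and the aryl bromide and benzyl ethers are inert at −78 °C.

Step 16
Reactants: 25 (2R,3S,4R)-7-benzyloxy-2-(TBP)-4-(LU)chroman-3-ol
Product: 26 robinetinidol-(4β→6)-gallocatechin (target)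
Conditions: H2 (1 atm), Pd(OH)2/C, Et3N (1.1 equiv), THF/MeOH (1:1), rt; filtration and concentration under argon
Reagents that add atoms: none
Why: Catalytic hydrogenolysis of the ten benzyl ethers with concurrent hydrodebromination at C8; the amine takes up the HBr so that the benzylic ether bonds and the interflavanyl bond do not meet acid.

## Compound list

1 | (+)-gallocatechin, (2R,3S)-2-(3,4,5-trihydroxyphenyl)chroman-3,5,7-triol | Oc1cc(O)c2C[C@H](O)[C@@H](c3cc(O)c(O)c(O)c3)Oc2c1 | starting material
2 | (2R,3S)-5,7-bis(benzyloxy)-2-[3,4,5-tris(benzyloxy)phenyl]chroman-3-ol | c1ccccc1COc1cc(OCc3ccccc3)c2C[C@H](O)[C@@H](c3cc(OCc4ccccc4)c(OCc4ccccc4)c(OCc4ccccc4)c3)Oc2c1 | intermediate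
3 | (2R,3S)-3,5,7-tris(benzyloxy)-2-[3,4,5-tris(benzyloxy)phenyl]chroman | c1ccccc1COc1cc(OCc3ccccc3)c2C[C@H](OCc3ccccc3)[C@@H](c3cc(OCc4ccccc4)c(OCc4ccccc4)c(OCc4ccccc4)c3)Oc2c1 | intermediate
4 | (2R,3S)-8-bromo-3,5,7-tris(benzyloxy)-2-[3,4,5-tris(benzyloxy)phenyl]chroman | c1c(OCc3ccccc3)c(Br)c2c(c1OCc3ccccc3)C[C@H](OCc3ccccc3)[C@@H](c1cc(OCc3ccccc3)c(OCc3ccccc3)c(OCc3ccccc3)c1)O2 | intermediate
5 | (2R,3S)-8-bromo-6-iodo-3,5,7-tris(benzyloxy)-2-[3,4,5-tris(benzyloxy)phenyl]chroman | Ic1c(OCc3ccccc3)c(Br)c2c(c1OCc3ccccc3)C[C@H](OCc3ccccc3)[C@@H](c1cc(OCc3ccccc3)c(OCc3ccccc3)c(OCc3ccccc3)c1)O2 | intermediate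
6 | 4-(benzyloxy)-2-hydroxybenzaldehyde | O=Cc1ccc(OCc2ccccc2)cc1O | starting material
7 | [(2R,3S)-8-bromo-3,5,7-tris(benzyloxy)-2-(3,4,5-tris(benzyloxy)phenyl)chroman-6-yl]magnesium chloride (LiCl complex) | Cl[Mg]c1c(OCc3ccccc3)c(Br)c2c(c1OCc3ccccc3)C[C@H](OCc3ccccc3)[C@@H](c1cc(OCc3ccccc3)c(OCc3ccccc3)c(OCc3ccccc3)c1)O2 | intermediate (not isolated)
8 | chloromagnesium 5-(benzyloxy)-2-formylphenolate | O=Cc1ccc(OCc2ccccc2)cc1O[Mg]Cl | intermediate (not isolated)
9 | (4-benzyloxy-2-hydroxyphenyl)[(2R,3S)-8-bromo-3,5,7-tris(benzyloxy)-2-(3,4,5-tris(benzyloxy)phenyl)chroman-6-yl]methanol, both carbinol epimers | c1ccccc1COc1ccc(c(O)c1)C(O)c1c(OCc3ccccc3)c(Br)c2c(c1OCc3ccccc3)C[C@H](OCc3ccccc3)[C@@H](c1cc(OCc3ccccc3)c(OCc3ccccc3)c(OCc3ccccc3)c1)O2 | intermediate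
10 | 2,2-dimethyl-1,3-dioxolane | CC1(C)OCCO1 | starting material
11 | 4-chloro-2,2-dimethyl-1,3-dioxolane (racemic) | CC1(C)OCC(Cl)O1 | intermediate
12 | 2,2-dimethyl-1,3-dioxole | CC1(C)OC=CO1 | intermediate
13 | (E)-3-(benzyloxy)-6-[(LU)methylidene]cyclohexa-2,4-dien-1-one, the ortho-quinone methide of ring A | O=C1C=C(OCc2ccccc2)C=C/C1=C\c1c(OCc3ccccc3)c(Br)c2c(c1OCc3ccccc3)C[C@H](OCc3ccccc3)[C@@H](c1cc(OCc3ccccc3)c(OCc3ccccc3)c(OCc3ccccc3)c1)O2 | intermediate (not isolated)
14 | (2S,3S,4R)-7-benzyloxy-4-(LU)-2,3-O-isopropylidenechroman-2,3-diol, all-cis | c1ccccc1COc1ccc2c(c1)O[C@H]3OC(C)(C)O[C@H]3[C@H]2c1c(OCc3ccccc3)c(Br)c2c(c1OCc3ccccc3)C[C@H](OCc3ccccc3)[C@@H](c1cc(OCc3ccccc3)c(OCc3ccccc3)c(OCc3ccccc3)c1)O2 | intermediate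
15 | (3S,4R)-7-benzyloxy-4-(LU)chroman-2,3-diol, both C2 epimers | c1ccccc1COc1ccc2c(c1)OC(O)[C@@H](O)[C@H]2c1c(OCc3ccccc3)c(Br)c2c(c1OCc3ccccc3)C[C@H](OCc3ccccc3)[C@@H](c1cc(OCc3ccccc3)c(OCc3ccccc3)c(OCc3ccccc3)c1)O2 | intermediate
16 | (3S,4R)-7-benzyloxy-4-(LU)chroman-2,3-diyl bis(2,2-dimethylpropanoate), both C2 epimers | c1ccccc1COc1ccc2c(c1)OC(OC(=O)C(C)(C)C)[C@@H](OC(=O)C(C)(C)C)[C@H]2c1c(OCc3ccccc3)c(Br)c2c(c1OCc3ccccc3)C[C@H](OCc3ccccc3)[C@@H](c1cc(OCc3ccccc3)c(OCc3ccccc3)c(OCc3ccccc3)c1)O2 | intermediate
17 | 5-bromo-1,2,3-trimethoxybenzene | COc1cc(Br)cc(OC)c1OC | starting material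
18 | 5-bromobenzene-1,2,3-triol | Oc1cc(Br)cc(O)c1O | intermediate
19 | 5-bromo-1,2,3-tris(benzyloxy)benzene | Brc1cc(OCc2ccccc2)c(OCc2ccccc2)c(OCc2ccccc2)c1 | intermediate
20 | [3,4,5-tris(benzyloxy)phenyl]lithium | [Li]c1cc(OCc2ccccc2)c(OCc2ccccc2)c(OCc2ccccc2)c1 | intermediate (not isolated)
21 | [3,4,5-tris(benzyloxy)phenyl]zinc bromide (LiBr complex, solution) | Br[Zn]c1cc(OCc2ccccc2)c(OCc2ccccc2)c(OCc2ccccc2)c1 | intermediate
22 | (3S,4R)-7-benzyloxy-2-bromo-4-(LU)chroman-3-yl 2,2-dimethylpropanoate, both C2 epimers | c1ccccc1COc1ccc2c(c1)OC(Br)[C@@H](OC(=O)C(C)(C)C)[C@H]2c1c(OCc3ccccc3)c(Br)c2c(c1OCc3ccccc3)C[C@H](OCc3ccccc3)[C@@H](c1cc(OCc3ccccc3)c(OCc3ccccc3)c(OCc3ccccc3)c1)O2 | intermediate (not isolated)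
23 | cis-fused 2-tert-butyl-1,3-dioxolan-2-ylium bromide spanning C2 and C3 of the chroman, on the face of the C4 aryl group | c1ccccc1COc1ccc2c(c1)O[C@H]3OC(C(C)(C)C)=[O+][C@H]3[C@H]2c1c(OCc3ccccc3)c(Br)c2c(c1OCc3ccccc3)C[C@H](OCc3ccccc3)[C@@H](c1cc(OCc3ccccc3)c(OCc3ccccc3)c(OCc3ccccc3)c1)O2.[Br-] | intermediate (not isolated)
24 | (2R,3S,4R)-7-benzyloxy-2-[3,4,5-tris(benzyloxy)phenyl]-4-(LU)chroman-3-yl 2,2-dimethylpropanoate | c1ccccc1COc1ccc2c(c1)O[C@H](c1cc(OCc3ccccc3)c(OCc3ccccc3)c(OCc3ccccc3)c1)[C@@H](OC(=O)C(C)(C)C)[C@H]2c1c(OCc3ccccc3)c(Br)c2c(c1OCc3ccccc3)C[C@H](OCc3ccccc3)[C@@H](c1cc(OCc3ccccc3)c(OCc3ccccc3)c(OCc3ccccc3)c1)O2 | intermediate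
25 | (2R,3S,4R)-7-benzyloxy-2-[3,4,5-tris(benzyloxy)phenyl]-4-(LU)chroman-3-ol | c1ccccc1COc1ccc2c(c1)O[C@H](c1cc(OCc3ccccc3)c(OCc3ccccc3)c(OCc3ccccc3)c1)[C@@H](O)[C@H]2c1c(OCc3ccccc3)c(Br)c2c(c1OCc3ccccc3)C[C@H](OCc3ccccc3)[C@@H](c1cc(OCc3ccccc3)c(OCc3ccccc3)c(OCc3ccccc3)c1)O2 | intermediate
26 | robinetinidol-(4β→6)-gallocatechin; upper unit (2R,3S,4R), lower unit (2R,3S) | Oc1ccc2c(c1)O[C@H](c1cc(O)c(O)c(O)c1)[C@@H](O)[C@H]2c1c(O)cc2c(c1O)C[C@H](O)[C@@H](c1cc(O)c(O)c(O)c1)O2 | target

## Step count and risk

Total steps: 16. Longest linear sequence: 11 steps (steps 1–5, 8–10, 14–16).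

Step 8 (key step).
- What may go wrong: the strongly stabilised methide may react slowly, so that the acid consumes the dioxole first (hydrolysis by the water set free, cationic oligomerisation). Endo or facial selectivity may erode, because the twisted di-ortho-substituted ring D aryl group may fit the catalyst pocket poorly. A stepwise addition may occur in which water captures the oxocarbenium ion. Acid-induced loss of ring D from the carbinol by retro-Friedel–Crafts cleavage is also conceivable.
- Fallback (known chemistry, from 4, returning at 25): (+)-dihydrorobinetin F1 is benzylated on its four phenols (BnBr, K2CO3, DMF, argon) to 7,3',4',5'-tetra-O-benzyldihydrorobinetin F2. NaBH4 in MeOH/THF reduces this to (2R,3S)-7-benzyloxy-2-(TBP)chroman-3,4-diol F3. Its C4 cation, generated with Me3SiOSO2CF3 in CH2Cl2 at −78 °C, is captured by an excess of 4, whose bromine leaves only C6 open. This gives 25 together with its C4 epimer, the 3,4-trans compound F4, from which 25 is separated by chromatography.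
- Cost of the fallback: cation capture favours the 3,4-trans isomer, so 25 is expected as the minor product; steps 5–15 are bypassed.

Step 14.
- What may go wrong: elimination of HBr from 22 to the enol pivalate of a 4H-chromene; transfer of the aryl group to the acyloxonium carbon in place of C2; ionisation without participation, giving both C2 epimers. All are favoured by the high temperature and by the weaker oxocarbenium stabilisation of an aryl ether oxygen.
- Fallback (known chemistry, from 15, returning at 25): lactol 15, in equilibrium with its open hydroxy-aldehyde, is treated with an excess of [3,4,5-tris(benzyloxy)phenyl]magnesium bromide F5 (from 19 and Mg in THF). This gives the open-chain triol (3R-configured diarylmethine, C1 carbinol epimers) F6. Ring C is then closed by acid-catalysed etherification through the benzylic cation of ring B (p-toluenesulfonic acid, CH2Cl2, 0 °C), which should prefer the 2,3-trans ether 25.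
- Cost of the fallback: control at C2 is thermodynamic only; steps 10 and 13–15 become unnecessary.

Step 5.
- What may go wrong: slow 1,2-addition of the di-ortho-substituted arylmagnesium to an aldehyde deactivated by its phenolate, so that protonation on work-up (return of 4) or halogen scrambling takes over.
- Fallback (from 5, returning at 9): the arylmagnesium 7 is quenched with DMF to give (2R,3S)-8-bromo-3,5,7-tris(benzyloxy)-2-(TBP)chroman-6-carbaldehyde F7. 4-Bromoresorcinol F8 is benzylated at the hydroxyl para to bromine (BnBr 1 equiv, K2CO3, acetone; the regioisomers are separated) to give 5-(benzyloxy)-2-bromophenol F9. Its O,C-dilithio derivative F10 (n-BuLi 2 equiv, THF, −78 → 0 °C) is small and unhindered and adds to F7, giving 9 directly with its phenol free.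

Step 16.
- What may go wrong: incomplete removal of ten benzyl groups or of the bromine; reductive opening of a benzylic C2–O1 bond on prolonged exposure; oxidation of the pyrogallol rings or acid-induced bond cleavage during isolation.
- Fallback (from 25, returning at 26): the bromine is first removed by bromine–lithium exchange (n-BuLi 2.2 equiv, THF, −78 °C, then MeOH) to give the 8-debromo deca-O-benzyl compound F11. The benzyl ethers are then cleaved without hydrogen by BCl3 with pentamethylbenzene as cation scavenger (CH2Cl2, −78 → −40 °C, MeOH quench).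

## Further compounds

F1 | step 8 | (+)-dihydrorobinetin, (2R,3R)-3,7-dihydroxy-2-(3,4,5-trihydroxyphenyl)chroman-4-one | O=C1c2ccc(O)cc2O[C@H](c2cc(O)c(O)c(O)c2)[C@H]1O
F2 | step 8 | (2R,3R)-7-benzyloxy-3-hydroxy-2-[3,4,5-tris(benzyloxy)phenyl]chroman-4-one | O=C1c2ccc(OCc3ccccc3)cc2O[C@H](c2cc(OCc3ccccc3)c(OCc3ccccc3)c(OCc3ccccc3)c2)[C@H]1O
F3 | step 8 | (2R,3S)-7-benzyloxy-2-[3,4,5-tris(benzyloxy)phenyl]chroman-3,4-diol (C4 epimers) | OC1c2ccc(OCc3ccccc3)cc2O[C@H](c2cc(OCc3ccccc3)c(OCc3ccccc3)c(OCc3ccccc3)c2)[C@H]1O
F4 | step 8 | (2R,3S,4S)-7-benzyloxy-2-[3,4,5-tris(benzyloxy)phenyl]-4-(LU)chroman-3-ol, the 3,4-trans C4 epimer of 25 | c1ccccc1COc1ccc2c(c1)O[C@H](c1cc(OCc3ccccc3)c(OCc3ccccc3)c(OCc3ccccc3)c1)[C@@H](O)[C@@H]2c1c(OCc3ccccc3)c(Br)c2c(c1OCc3ccccc3)C[C@H](OCc3ccccc3)[C@@H](c1cc(OCc3ccccc3)c(OCc3ccccc3)c(OCc3ccccc3)c1)O2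
F5 | step 14 | [3,4,5-tris(benzyloxy)phenyl]magnesium bromide | Br[Mg]c1cc(OCc2ccccc2)c(OCc2ccccc2)c(OCc2ccccc2)c1
F6 | step 14 | (2S,3R)-3-(4-benzyloxy-2-hydroxyphenyl)-3-(LU)-1-[3,4,5-tris(benzyloxy)phenyl]propane-1,2-diol (C1 epimers) | c1ccccc1COc1ccc(c(O)c1)[C@@H]([C@H](O)C(O)c1cc(OCc3ccccc3)c(OCc3ccccc3)c(OCc3ccccc3)c1)c1c(OCc3ccccc3)c(Br)c2c(c1OCc3ccccc3)C[C@H](OCc3ccccc3)[C@@H](c1cc(OCc3ccccc3)c(OCc3ccccc3)c(OCc3ccccc3)c1)O2
F7 | step 5 | (2R,3S)-8-bromo-3,5,7-tris(benzyloxy)-2-[3,4,5-tris(benzyloxy)phenyl]chroman-6-carbaldehyde | O=Cc1c(OCc3ccccc3)c(Br)c2c(c1OCc3ccccc3)C[C@H](OCc3ccccc3)[C@@H](c1cc(OCc3ccccc3)c(OCc3ccccc3)c(OCc3ccccc3)c1)O2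
F8 | step 5 | 4-bromoresorcinol | Oc1ccc(Br)c(O)c1
F9 | step 5 | 5-(benzyloxy)-2-bromophenol | Oc1cc(OCc2ccccc2)ccc1Br
F10 | step 5 | lithium 5-(benzyloxy)-2-lithiophenolate | [Li]Oc1cc(OCc2ccccc2)ccc1[Li]
F11 | step 16 | (2R,3S,4R)-7-benzyloxy-2-[3,4,5-tris(benzyloxy)phenyl]-4-[(2R,3S)-3,5,7-tris(benzyloxy)-2-(3,4,5-tris(benzyloxy)phenyl)chroman-6-yl]chroman-3-ol | c1ccccc1COc1ccc2c(c1)O[C@H](c1cc(OCc3ccccc3)c(OCc3ccccc3)c(OCc3ccccc3)c1)[C@@H](O)[C@H]2c1c(OCc3ccccc3)cc2c(c1OCc3ccccc3)C[C@H](OCc3ccccc3)[C@@H](c1cc(OCc3ccccc3)c(OCc3ccccc3)c(OCc3ccccc3)c1)O2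
A1 | alternative 1 | nona-O-benzyl target with both 3-hydroxyls free | c1ccccc1COc1ccc2c(c1)O[C@H](c1cc(OCc3ccccc3)c(OCc3ccccc3)c(OCc3ccccc3)c1)[C@@H](O)[C@H]2c1c(OCc3ccccc3)cc2c(c1OCc3ccccc3)C[C@H](O)[C@@H](c1cc(OCc3ccccc3)c(OCc3ccccc3)c(OCc3ccccc3)c1)O2
A2 | alternative 1 | bis(trans-epoxide) diphenol: diarylmethine carrying the 2-hydroxy-4-benzyloxyphenyl ring, one 3-aryloxiran-2-yl group, and a ring D phenol with an (3-aryloxiran-2-yl)methyl side chain | c1ccccc1COc1ccc(c(O)c1)[C@@H]([C@@H]2O[C@H]2c2cc(OCc3ccccc3)c(OCc3ccccc3)c(OCc3ccccc3)c2)c1c(OCc3ccccc3)cc(O)c(C[C@@H]2O[C@H]2c2cc(OCc3ccccc3)c(OCc3ccccc3)c(OCc3ccccc3)c2)c1OCc3ccccc3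
A3 | alternative 2 | protected target with free 4-hydroxyl on ring E, free lower 3-hydroxyl and upper 3-O-silyl ether | c1ccccc1COc1ccc2c(c1)O[C@H](c1cc(OCc3ccccc3)c(OCc3ccccc3)c(OCc3ccccc3)c1)[C@@H](O[Si](C)(C)C(C)(C)C)[C@H]2c1c(OCc3ccccc3)cc2c(c1OCc3ccccc3)C[C@H](O)[C@@H](c1cc(OCc3ccccc3)c(O)c(OCc3ccccc3)c1)O2
A4 | alternative 2 | upper unit carrying a ring D phenol with a 2-hydroxy-3-(4-hydroxy-3,5-dibenzyloxyphenyl)propyl side chain | c1ccccc1COc1ccc2c(c1)O[C@H](c1cc(OCc3ccccc3)c(OCc3ccccc3)c(OCc3ccccc3)c1)[C@@H](O[Si](C)(C)C(C)(C)C)[C@H]2c1c(OCc3ccccc3)cc(O)c(C[C@H](O)Cc2cc(OCc3ccccc3)c(O)c(OCc3ccccc3)c2)c1OCc3ccccc3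
A5 | alternative 3 | protected target with benzyl ethers on the upper unit and methoxymethyl and silyl ethers on the lower unit | c1ccccc1COc1ccc2c(c1)O[C@H](c1cc(OCc3ccccc3)c(OCc3ccccc3)c(OCc3ccccc3)c1)[C@@H](OCc3ccccc3)[C@H]2c1c(OCOC)cc2c(c1OCOC)C[C@H](O[Si](C)(C)C(C)(C)C)[C@@H](c1cc(OCOC)c(OCOC)c(OCOC)c1)O2
A6 | alternative 3 | open-chain bromo alcohol: 3-(2-bromo-4-benzyloxyphenyl)-2-benzyloxy-3-(protected lower unit)-1-[3,4,5-tris(benzyloxy)phenyl]propan-1-ol | c1ccccc1COc1ccc(c(Br)c1)[C@@H]([C@H](OCc3ccccc3)[C@H](O)c1cc(OCc3ccccc3)c(OCc3ccccc3)c(OCc3ccccc3)c1)c1c(OCOC)cc2c(c1OCOC)C[C@H](O[Si](C)(C)C(C)(C)C)[C@@H](c1cc(OCOC)c(OCOC)c(OCOC)c1)O2
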